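Late in a closed flask, X goes on rising at a slow fractional rate on whatever is not yet X, and that rate is the number we carry through the set-ups below, in which J turns into X.

| setting | delta | epsilon | alpha | elm | larch | cedar | alder |
|---|---|---|---|---|---|---|---|
| J | 0.69 M | 0.34 M | 1.4 M | 0.69 M | 0.69 M | 0.69 M | 0.69 M |
| remark | run made earlier | run made earlier | run made earlier | everything together in a closed stirred flask, run for 40 min | one stirred flow tank at steady state, fed with the mixture as stated, mean residence time 40 min | plug flow through a tube for 40 min, no back-mixing | a single well-mixed tank run continuously and read at steady state, 120 min in it on average |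
| time |  |  |  | 40 min |  | 40 min |  |

| run | time / min | X / % | J / % |
|---|---|---|---|
| delta | 5.00 | 2.3 | 38.1 |
| delta | 15.0 | 15.5 | 11.9 |
| delta | 25.0 | 24.8 | 10.3 |
| delta | 40.0 | 37.9 | 8.7 |
| epsilon | 5.00 | 5.2 | 38.4 |
| epsilon | 15.0 | 14.4 | 12.1 |
| epsilon | 25.0 | 25.9 | 10.9 |
| epsilon | 40.0 | 36.3 | 7.0 |
| alpha | 5.00 | 3.3 | 36.2 |
| alpha | 15.0 | 13.1 | 13.3 |
| alpha | 25.0 | 24.6 | 11.8 |
| alpha | 40.0 | 37.4 | 8.0 |

(scatter of a reading: 1 percentage point)

- the stated concentrations are those of everything mixed, before any reaction; amounts are the same in each set-up
- the earlier runs were read with a standard deviation of 1 percentage point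
- the earlier runs were made in a closed, stirred flask
- a reading or a percentage of X counts all its forms, free or not
- a reading of J is of its free form alone

1. the set-up with the highest amount of X at the outlet or at the end, in percent of the J put in ("none" if the first two lie within 2 percentage points) (elm / larch / cedar / alder / none)
2. amount of X at the outlet or at the end, in percent of the J put in, elm
3. amount of X at the outlet or at the end, in percent of the J put in, larch
4. amount of X at the outlet or at the end, in percent of the J put in, cedar
5. amount of X at the outlet or at the end, in percent of the J put in, alder

We read the ladder from the fast end. The closed runs differ by about their scatter of 1 percentage point, although [J] at the start spans 0.34 M to 1.4 M, so we average them and treat the steps as first-order. J reads 37.6% at 5.00 min and 12.4% at 15.0 min, when X reads 14.3%. So 73.3% of the charge sits in a pool that neither reading shows. The fall of J towards its plateau gives a fast rate r, read as 0.250 min⁻¹.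

At 40.0 min X reads 37.2%. The next rung is the slow rate s, the fractional rate at which the part not yet X becomes X once the pool has filled, read between 15.0 min and 40.0 min as 0.0124 min⁻¹. Since r is 20.2 times s, the pool is the resting state and the step out of it is the rate-limiting step.

Elm and cedar give J the same 40 min, so we take the mean reading 37.2% for both. For two such rungs in one well-mixed tank of mean residence time τ, taken as one-way steps, the share of X is sτ over one plus sτ, times the correction factor rτ over one plus rτ. By our reckoning larch, with 40 min on average, gets 30.2%, and alder, with 120 min on average, gets 57.9%, more than the others.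

The forecast gives 37% for elm, 30% for larch, 37% for cedar and 58% for alder, with alder best: “Alder wins simply through its longer residence time.”

The flask gives 37.4% for elm, 30.2% for larch, 37.4% for cedar and 54.1% for alder, so alder is best.

    D ⇌ X (K = 6.86, k = 2.65 × 10⁻⁴ s⁻¹)
    J ⇌ D (K = 6.60, k = 0.00375 s⁻¹)
    J + X ⇌ L, settled at all times (K = 0.320 L mol⁻¹)

Carried on, s of 0.0124 min⁻¹ in the tank rule gives 30.2% beside the 30.2% of larch, and 57.9% beside the 54.1% of alder, 3.8 points above it. By forward rates alone, J turns into D with a half-life of 3.1 min and D into X with 44 min, which is 14.2 times as long. Cedar ends with 53.4% of the J charged standing as D. Larch has 51.7% as D at its outlet.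

(The readings were computed with constants of no real substance, and the scatter is random.)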